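The data come from a simulation with made-up constants; noise was put on by code.

Time is the cheap measure here: 2.5 d is twice the last reading of either earlier run, so it pays to work in powers of ten of electrophile lost.

| setting | midnight | summer | grey | ochre | red |
|---|---|---|---|---|---|
| electrophile | 0.36 M | 0.36 M | 0.36 M | 0.36 M | 0.36 M |
| nucleophile | 1 equiv | 1 equiv | 1.00 equiv | 1.00 equiv | 1.00 equiv |
| free base | 0.20 equiv | 0.79 equiv | 0.300 equiv | 0.600 equiv | 1.20 equiv |
| remark | run made earlier | run made earlier |  |  |  |
| time |  |  | 2.5 d | 2.5 d | 2.5 d |

| run | time / h | electrophile / % | target / % |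
|---|---|---|---|
| midnight | 4.00 | 75 | 17 |
| midnight | 8.00 | 66 | 17 |
| midnight | 12.0 | 52 | 20 |
| midnight | 15.0 | 45 | 18 |
| midnight | 20.0 | 40 | 16 |
| midnight | 25.0 | 36 | 14 |
| midnight | 30.0 | 32 | 15 |
| summer | 4.00 | 78 | 18 |
| summer | 8.00 | 56 | 23 |
| summer | 12.0 | 49 | 16 |
| summer | 15.0 | 42 | 23 |
| summer | 20.0 | 31 | 18 |
| summer | 25.0 | 25 | 20 |
| summer | 30.0 | 20 | 22 |

(each reading ± 2 percentage points)

1. part of the electrophile that has reacted at the end, grey
2. part of the electrophile that has reacted at the end, ochre
3. part of the electrophile that has reacted at the end, red
4. what raising the equivalents of free base from its lowest to its highest value here does to the part of the electrophile that has reacted (changes below 5 percentage points count as none) (it falls / it rises / no change)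



How fast does a flask rich in base fall? The summer run drops to 20 % in 30.0 h, which gives a decade rate, the powers of ten of electrophile lost per hour, of 0.0233 h⁻¹. Held for 2.5 d, that rate gives a depth of 1.40 decades, so 4.00 % is left and 96.0 % has reacted. This reckoning takes that as the estimate for red, which holds more base than the summer run.

Does little base cost depth? At 15.0 h the midnight run reads 45 % and the summer run 42 %, but from 20.0 h to 30.0 h the midnight run falls at 0.00969 h⁻¹ against 0.0190 h⁻¹ for the summer run over the same stretch, a ratio read as 1.96. A straight continuation of that stretch from the midnight run's last reading to 2.5 d gives 0.786 decades, or 83.6 % reacted, taken here as a rough estimate, not a bound, for grey, which holds more base than the midnight run.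

Is the spread a change? The gap between the two estimates, 12 percentage points, exceeds the margin, so this reckoning expects conversion to rise with base.

The forecast gives 86 %, 94 % and 97 %, and says it rises, on the ground that “base seems to keep the nucleophile free”. Its grey and its red both stand above this reckoning.

The flask gives 82.7 %, 90.5 % and 92.3 %: it rises, by 9.6 points.

    electrophile + target → side product (k = 0.168 M⁻¹ h⁻¹)
    target ⇌ isomer of the product (K = 1.80, k = 0.137 h⁻¹)
    electrophile + nucleophile → acid set free + target (k = 0.207 M⁻¹ h⁻¹)
    nucleophile + acid set free ⇌ protonated nucleophile, settled at all times (K = 936 M⁻¹)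
    acid set free + free base ⇌ salt of the base, settled at all times (K = 1.44 × 10⁵ M⁻¹)

Free base still free at the end is 0.139 % of its charge in grey and 39.0 % in red. Red itself reaches a depth of 1.11 decades, against the 1.40 reckoned. The neighbour at 0.090 M, on red's recipe, stands at a quarter of red's concentration. Scaling the decade rate by that factor, as suits steps with two partners, gives 0.349 decades and 44.7 % left, and that neighbour holds 42 %.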